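Rings: A is the methoxy-bearing 1,2,3-trisubstituted ring, B the meta-phenylene, C the phenol ring (C-1 bridge carbon, C-3 ether oxygen to D, C-4 hydroxyl) and D the para-phenylene.
Cuts, in retrosynthetic order: the bridge CH2 on C-1 of ring C goes back to C=O; the C-1(ring C)–carbonyl bond is cut by a reverse acyl shift onto the C-4 oxygen; then the ester C–O bond, the A–D ethano bridge (Wittig, hydrogenation) and both diaryl ether C–O bonds (fluoride displacement).
Enabling feature: C-1 of ring C lies para to the hydroxyl-bearing C-4. The C-4 oxygen can therefore first carry the arylacetyl arm of ring B as an ester and then hand it to C-1, and lactone and ketone are both 18-membered.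
Forward: the A–O–B and C–O–D halves are made and joined at the A–D bridge. The chain is closed to the macrolactone (first macrocycle), isomerised to the macrocyclic ketone (second macrocycle, same size) and deoxygenated.
Stereochemistry: the target has no stereocentre and no alkene. Hydrogenation erases the E/Z mixture of the Wittig step, and the carbinol centre passed in the last step is removed again.

Key step: step 9

Assumption: any conformational chirality of the 18-membered cyclophane is taken to be lost by fast ring flipping at room temperature, so the target is treated as achiral.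

Step 1
Reactants: 1 2-fluoro-3-methoxybenzaldehyde; 2 methyl 3-hydroxyphenylacetate
Product: 3 methyl 2-[3-(2-formyl-6-methoxyphenoxy)phenyl]acetate
Conditions: K2CO3, DMF, 110 °C, N2
Reagents that add atoms: none
Why: Nucleophilic aromatic substitution by addition–elimination, in which the ortho formyl group stabilises the Meisenheimer adduct, fluoride is the best leaving group for this mechanism, and carbonate is too weak a base to enolise the arylacetate to a harmful extent.

Step 2
Reactants: 4 2-(benzyloxy)phenol; 5 4-fluorobenzaldehyde
Product: 6 4-[2-(benzyloxy)phenoxy]benzaldehyde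
Conditions: K2CO3, DMF, 120 °C
Reagents that add atoms: none
Why: Nucleophilic aromatic substitution of a para-formyl-activated aryl fluoride by a phenoxide, a standard entry to diaryl ethers that leaves the benzyl ether untouched.

Step 3
Reactants: 6 4-[2-(benzyloxy)phenoxy]benzaldehyde
Product: 7 {4-[2-(benzyloxy)phenoxy]phenyl}methanol
Conditions: NaBH4, MeOH–THF, 0 °C
Reagents that add atoms: none
Why: Borohydride reduction of an aromatic aldehyde, the only reducible group present.

Step 4
Reactants: 7 {4-[2-(benzyloxy)phenoxy]phenyl}methanol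
Product: 8 {4-[2-(benzyloxy)phenoxy]benzyl}triphenylphosphonium bromide
Conditions: PPh3·HBr, MeCN, reflux
Reagents that add atoms: triphenylphosphine hydrobromide, [Br-].c1ccc(cc1)[PH+](c1ccccc1)c1ccccc1
Why: Direct phosphonium salt formation from a benzylic alcohol, in which the para-aryloxy group eases acid-induced loss of water, triphenylphosphine captures the benzylic carbon, and the aryl benzyl ether tolerates this mild acid source.

Step 5
Reactants: 8 {4-[2-(benzyloxy)phenoxy]benzyl}triphenylphosphonium bromide; 3 methyl 2-[3-(2-formyl-6-methoxyphenoxy)phenyl]acetate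
Product: 10 methyl 2-{3-[2-(2-{4-[2-(benzyloxy)phenoxy]phenyl}ethenyl)-6-methoxyphenoxy]phenyl}acetate (E/Z mixture), via phosphonium ylide 9 (not isolated)
Conditions: K2CO3, 18-crown-6 (cat.), CH2Cl2, reflux
Reagents that add atoms: none
Why: Wittig olefination with a semistabilised benzylide generated by solid–liquid phase transfer, mild enough for the methyl ester, and the alkene geometry is irrelevant because the double bond is saturated next.

Step 6
Reactants: 10 methyl 2-{3-[2-(2-{4-[2-(benzyloxy)phenoxy]phenyl}ethenyl)-6-methoxyphenoxy]phenyl}acetate (E/Z mixture)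
Product: 11 methyl 2-{3-[2-(2-{4-(2-hydroxyphenoxy)phenyl}ethyl)-6-methoxyphenoxy]phenyl}acetate
Conditions: H2 (1 atm), 10% Pd/C, EtOAc–MeOH, rt
Reagents that add atoms: none
Why: Catalytic hydrogenation saturates the stilbene and hydrogenolyses the aryl benzyl ether in one operation, while ester, methyl ether and diaryl ethers are inert.

Step 7
Reactants: 11 methyl 2-{3-[2-(2-{4-(2-hydroxyphenoxy)phenyl}ethyl)-6-methoxyphenoxy]phenyl}acetate
Product: 12 2-{3-[2-(2-{4-(2-hydroxyphenoxy)phenyl}ethyl)-6-methoxyphenoxy]phenyl}acetic acid (seco acid)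
Conditions: LiOH, THF–MeOH–H2O, rt; then 1 M HCl
Reagents that add atoms: lithium hydroxide, [Li+].[OH-]
Why: Saponification of an unhindered methyl ester, followed by acidification to the free hydroxy acid.

Step 8
Reactants: 12 seco acid
Product: 14 18-membered macrolactone in which the ring B CH2C(=O) group is esterified to the ring C oxygen ortho to the ring D ether oxygen, via mixed anhydride 13 (not isolated)
Conditions: MNBA, DMAP, CH2Cl2, 12 added by syringe pump over 12 h, final 1 mM, rt
Reagents that add atoms: 2-methyl-6-nitrobenzoic anhydride (MNBA), Cc1cccc([N+](=O)[O-])c1C(=O)OC(=O)c1c(C)cccc1[N+](=O)[O-] (its aroyl group is held only in 13 and leaves again before 14)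
Why: Shiina macrolactonisation, in which MNBA turns the acid into mixed anhydride 13, DMAP passes the less hindered arylacetyl group to the phenol oxygen, and slow addition keeps the seco acid dilute enough for the 18-membered closure to beat dimer formation.

Step 9
Reactants: 14 18-membered macrolactone
Product: 16 18-membered macrocyclic ketone (ring B–CH2–C(=O)–ring C) whose carbonyl stands para to the freed ring C hydroxyl, via seco acylium ion 15 (not isolated)
Conditions: TfOH–TFA (1:9 v/v), 1 mM, 0 °C to rt; then ice-cold aq NaHCO3
Reagents that add atoms: none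
Why: Proposed new method: in this strongly acidic, weakly nucleophilic medium the ester carbonyl of 14 is protonated and the acyl–oxygen bond ionises to arylacetylium ion 15, which stays tied to the freed 2-aryloxyphenol through rings B, A and D; the cation then attacks ring C in a Friedel–Crafts step, and loss of the ring proton gives ketone 16, which is protonated and so neither ionises back nor reacts further. The closest known reaction types are the para-selective Fries rearrangement of phenyl and guaiacyl esters in sulfonic acids, the high-dilution Friedel–Crafts acylation that closes cyclophanones, and the photochemical Fries ring contraction of aryl macrolactones, known for ortho shifts; the acid-promoted para shift across a macrocycle is the untested part. The one ring formed is the 18-membered ring of 16, closed end to end by attack of C-1 of ring C on the sp carbon of the acylium ion (formally 18-exo-dig), so ring C changes from ortho-bridged through oxygen to meta-bridged through carbon while the ring size stays 18. Site selectivity on ring C rests on three points: the free hydroxyl is a stronger donor than the aryloxy group (guaiacyl esters shift para to the hydroxyl), low temperature and a polar medium favour para over ortho, and the ortho path, also 18-membered, would force the hydroxyl-bearing carbon to point into the ring. Ring selectivity rests on geometry: the tethered cation can reach the activated carbon para to methoxy in ring A and the carbons of ring D only through strained 9- to 13-membered cyclophane rings, so these sites compete only between molecules, which the 1 mM dilution suppresses. No stereocentre is formed.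

Step 10
Reactants: 16 18-membered macrocyclic ketone
Product: 18 target CNP0309263.0, via benzylic carbinol 17 (not isolated)
Conditions: Et3SiH (excess), TFA–CH2Cl2 (1:1), rt to 40 °C
Reagents that add atoms: none
Why: Ionic hydrogenation, in which TFA protonates the donor-substituted aryl ketone, Et3SiH delivers hydride to give racemic carbinol 17, the para-hydroxybenzylic cation from 17 takes a second hydride, and any stilbene formed by proton loss is reprotonated and reduced to the same methylene compound.

Compound list
1 | 2-fluoro-3-methoxybenzaldehyde | COc1cccc(C=O)c1F | starting material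
2 | methyl 3-hydroxyphenylacetate | COC(=O)Cc1cccc(O)c1 | starting material
3 | methyl 2-[3-(2-formyl-6-methoxyphenoxy)phenyl]acetate | COC(=O)Cc1cccc(Oc2c(C=O)cccc2OC)c1 | intermediate
4 | 2-(benzyloxy)phenol | Oc1ccccc1OCc1ccccc1 | starting material
5 | 4-fluorobenzaldehyde | O=Cc1ccc(F)cc1 | starting material
6 | 4-[2-(benzyloxy)phenoxy]benzaldehyde | O=Cc1ccc(Oc2ccccc2OCc2ccccc2)cc1 | intermediate
7 | {4-[2-(benzyloxy)phenoxy]phenyl}methanol | OCc1ccc(Oc2ccccc2OCc2ccccc2)cc1 | intermediate
8 | {4-[2-(benzyloxy)phenoxy]benzyl}triphenylphosphonium bromide | [Br-].c1ccc(cc1)COc1ccccc1Oc1ccc(cc1)C[P+](c1ccccc1)(c1ccccc1)c1ccccc1 | intermediate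
9 | phosphonium ylide from 8 (not isolated) | c1ccc(cc1)COc1ccccc1Oc1ccc(cc1)C=P(c1ccccc1)(c1ccccc1)c1ccccc1 | intermediate
10 | methyl 2-{3-[2-(2-{4-[2-(benzyloxy)phenoxy]phenyl}ethenyl)-6-methoxyphenoxy]phenyl}acetate (E/Z mixture) | COC(=O)Cc1cccc(Oc2c(C=Cc3ccc(Oc4ccccc4OCc4ccccc4)cc3)cccc2OC)c1 | intermediate
11 | methyl 2-{3-[2-(2-{4-(2-hydroxyphenoxy)phenyl}ethyl)-6-methoxyphenoxy]phenyl}acetate | COC(=O)Cc1cccc(Oc2c(CCc3ccc(Oc4ccccc4O)cc3)cccc2OC)c1 | intermediate
12 | 2-{3-[2-(2-{4-(2-hydroxyphenoxy)phenyl}ethyl)-6-methoxyphenoxy]phenyl}acetic acid (seco acid) | OC(=O)Cc1cccc(Oc2c(CCc3ccc(Oc4ccccc4O)cc3)cccc2OC)c1 | intermediate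
13 | mixed anhydride of 12 and 2-methyl-6-nitrobenzoic acid (not isolated) | Cc1cccc([N+](=O)[O-])c1C(=O)OC(=O)Cc1cccc(Oc2c(CCc3ccc(Oc4ccccc4O)cc3)cccc2OC)c1 | intermediate
14 | 18-membered macrolactone (aryl arylacetate, key-step precursor) | COc1cccc2c1Oc1cccc(c1)CC(=O)Oc1ccccc1Oc1ccc(cc1)CC2 | intermediate
15 | seco acylium ion tethered to the free 2-aryloxyphenol (not isolated) | COc1cccc(CCc2ccc(Oc3ccccc3O)cc2)c1Oc1cccc(CC#[O+])c1 | intermediate
16 | 18-membered macrocyclic para-hydroxyaryl ketone (key-step product) | COc1cccc2c1Oc1cccc(c1)CC(=O)c1ccc(O)c(c1)Oc1ccc(cc1)CC2 | intermediate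
17 | macrocyclic benzylic carbinol, racemic (not isolated) | COc1cccc2c1Oc1cccc(c1)CC(O)c1ccc(O)c(c1)Oc1ccc(cc1)CC2 | intermediate
18 | CNP0309263.0 | COc1cccc2c1Oc1cccc(c1)CCc1ccc(O)c(c1)Oc1ccc(cc1)CC2 | target

Total step count: 10. Longest linear sequence: 9 (steps 2 to 10).

Steps most likely to fail

Step 9. Several processes could defeat the shift.
- The ionised acyl arm may be captured between molecules, chiefly at the carbon para to methoxy in ring A of a second molecule.
- It may settle ortho to the hydroxyl or para to the aryloxy group of ring C.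
- It may lose carbon monoxide, or simply return to oxygen without ever reaching carbon.

The fallback uses known chemistry only. It sets out from 11, comes back at 18, and makes the same ring C–bridge bond by cross-coupling.
- Phenol 11 is brominated para to the hydroxyl with Bu4NBr3 (CH2Cl2–MeOH, rt) to the para-bromophenol F1.
- BnBr and K2CO3 in acetone give the benzyl ether F2, and LiBH4 in THF reduces the ester to the primary alcohol F3.
- MsCl and Et3N give the mesylate F4, and t-BuOK (THF, 0 °C) eliminates it to the styrene F5.
- 9-BBN-H in THF adds to the vinyl group to give the B-alkyl borane F6.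
- F6 is run slowly into Pd(dppf)Cl2 and Cs2CO3 in DMF–THF–H2O at 60 °C (B-alkyl Suzuki–Miyaura macrocyclisation) to close the O-benzyl macrocycle F7.
- H2 over Pd/C removes the benzyl group and gives 18.

Step 8. Chain growth to dimeric and oligomeric esters, or ketene formation from the activated arylacetic acid followed by self-condensation, may outrun the ring closure. The fallback sets out from 3 and 8 and comes back at 14. The ester bond is made between two molecules, and the ring is closed at the A–D bridge instead.
- LiOH hydrolysis of 3 gives the aldehyde acid F8.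
- Hydrogenolysis of 8 (H2, Pd/C, MeOH) gives the phenolic phosphonium bromide F9.
- EDC·HCl and catalytic DMAP in CH2Cl2 join them to the aryl ester phosphonium salt F10.
- Slow addition of F10 to K2CO3 and 18-crown-6 in refluxing CH2Cl2 forms the tethered ylide F11.
- F11 closes by intramolecular Wittig reaction to the macrocyclic stilbene lactone F12 (E/Z mixture).
- H2 over Pd/C in EtOAc saturates the alkene and gives 14.

Step 1. Displacement at a carbon flanked by formyl and methoxy may be slow. Prolonged heating would then let aldol-type condensation of the arylacetate methylene with the aldehyde compete. The fallback sets out from 2 and comes back at 3. The addition–elimination is replaced by a copper-catalysed Ullmann-type ether coupling of 2 with commercial 2-bromo-3-methoxybenzaldehyde (CuI, N,N-dimethylglycine, Cs2CO3, dioxane, 90 °C). The ortho formyl group assists the copper step, and the less polar medium disfavours enolate chemistry. This fallback makes no compound outside the list (F0).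

Further compounds
F1 | step 9 | methyl 2-{3-[2-(2-{4-(5-bromo-2-hydroxyphenoxy)phenyl}ethyl)-6-methoxyphenoxy]phenyl}acetate | COC(=O)Cc1cccc(Oc2c(CCc3ccc(Oc4cc(Br)ccc4O)cc3)cccc2OC)c1
F2 | step 9 | methyl 2-{3-[2-(2-{4-[2-(benzyloxy)-5-bromophenoxy]phenyl}ethyl)-6-methoxyphenoxy]phenyl}acetate | COC(=O)Cc1cccc(Oc2c(CCc3ccc(Oc4cc(Br)ccc4OCc4ccccc4)cc3)cccc2OC)c1
F3 | step 9 | 2-{3-[2-(2-{4-[2-(benzyloxy)-5-bromophenoxy]phenyl}ethyl)-6-methoxyphenoxy]phenyl}ethanol | OCCc1cccc(Oc2c(CCc3ccc(Oc4cc(Br)ccc4OCc4ccccc4)cc3)cccc2OC)c1
F4 | step 9 | methanesulfonate of F3 | CS(=O)(=O)OCCc1cccc(Oc2c(CCc3ccc(Oc4cc(Br)ccc4OCc4ccccc4)cc3)cccc2OC)c1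
F5 | step 9 | ring B styrene: 1-{2-[4-(2-benzyloxy-5-bromophenoxy)phenyl]ethyl}-2-(3-ethenylphenoxy)-3-methoxybenzene | C=Cc1cccc(Oc2c(CCc3ccc(Oc4cc(Br)ccc4OCc4ccccc4)cc3)cccc2OC)c1
F6 | step 9 | B-alkyl-9-borabicyclo[3.3.1]nonane adduct of F5 | C(Cc1cccc(Oc2c(CCc3ccc(Oc4cc(Br)ccc4OCc4ccccc4)cc3)cccc2OC)c1)B1C2CCCC1CCC2
F7 | step 9 | O-benzyl ether of the target macrocycle | COc1cccc2c1Oc1cccc(c1)CCc1ccc(OCc3ccccc3)c(c1)Oc1ccc(cc1)CC2
F8 | step 8 | 2-[3-(2-formyl-6-methoxyphenoxy)phenyl]acetic acid | COc1cccc(C=O)c1Oc1cccc(CC(=O)O)c1
F9 | step 8 | [4-(2-hydroxyphenoxy)benzyl]triphenylphosphonium bromide | [Br-].Oc1ccccc1Oc1ccc(C[P+](c2ccccc2)(c2ccccc2)c2ccccc2)cc1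
F10 | step 8 | aryl ester of F8 and F9 (aldehyde phosphonium bromide) | [Br-].COc1cccc(C=O)c1Oc1cccc(CC(=O)Oc2ccccc2Oc2ccc(C[P+](c3ccccc3)(c3ccccc3)c3ccccc3)cc2)c1
F11 | step 8 | ylide from F10 | COc1cccc(C=O)c1Oc1cccc(CC(=O)Oc2ccccc2Oc2ccc(C=P(c3ccccc3)(c3ccccc3)c3ccccc3)cc2)c1
F12 | step 8 | macrocyclic stilbene lactone (E/Z mixture) | COc1cccc2c1Oc1cccc(c1)CC(=O)Oc1ccccc1Oc1ccc(cc1)C=C2
F0 | step 1 | none | none
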